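**Retrosynthetic overview**

1. Target 19 comes from hydrogenolysis of the nona-benzyl ether 18. The lower 4-hydroxyl of 18 comes from hydrolysis of a 4-arylthio group (17) that stays inert during the interflavan coupling.
2. The interflavan C4–C6 bond comes from Friedel–Crafts alkylation of the lower unit 16 by the C4 cation of the upper flavan-4-ol 13, with attack anti to the 3-benzyloxy group.
3. 13 and 15 come from enantioselective hydrogenation of the flavonol ethers 8 and 11, which sets C2, C3 and C4 of each unit in one step.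
4. Ring C of 8 is made from fluoro ketone 5 and aroyl chloride 6 in one operation: C-acylation (C2–C3), then SNAr (O1–C8a). The enabling feature is that C8a of ring A is ortho to C4a, so C4 carried as a carbonyl acidifies C3–H and activates the C8a–F bond, while O1 and C2 arrive together as the aroyl C=O. Ring C of 11 is made the same way from 5 and 9.
5. Ring order: ring C of the upper unit (step 3), then ring C of the lower unit (step 4). Rings A and B are bought as 3-fluorocatechol and the two benzoyl chlorides.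

Key step: step 3

Remark: compounds 3, 6 and 9 are taken as catalogue reagents, and 13 and 15 are drawn as the expected all-cis C4 alcohols, although either C4 epimer would serve because C4 is ionised in the next step of each unit.

**Route**

Step 1
Reactants: 1 3-fluorobenzene-1,2-diol
Product: 2 1,2-bis(benzyloxy)-3-fluorobenzene
Conditions: BnBr (2.3 equiv), K2CO3, DMF, 60 °C
Reagents that add atoms: benzyl bromide, BrCc1ccccc1
Why: Williamson O-benzylation of both phenols should proceed cleanly, and the benzyl ethers should survive strong base, Lewis acid at low temperature and the ruthenium-catalysed hydrogenation before being removed together at the end.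

Step 2
Reactants: 2 1,2-bis(benzyloxy)-3-fluorobenzene; 3 2-(benzyloxy)-N-methoxy-N-methylacetamide
Product: 5 2-(benzyloxy)-1-[3,4-bis(benzyloxy)-2-fluorophenyl]ethan-1-one, via aryllithium 4 (not isolated)
Conditions: n-BuLi (1.05 equiv), THF, −78 °C; then 3, −78 → 0 °C; aq. work-up
Reagents that add atoms: none
Why: Fluorine-directed ortho-lithiation should occur at the ring C–H next to fluorine (the most acidic position, and at −78 °C faster than benzylic deprotonation or LiF loss), and acylation of the aryllithium with a Weinreb amide stops at the ketone because the chelated tetrahedral adduct prevents over-addition.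

Step 3
Reactants: 5 2-(benzyloxy)-1-[3,4-bis(benzyloxy)-2-fluorophenyl]ethan-1-one; 6 4-(benzyloxy)benzoyl chloride
Product: 8 3,7,8-tris(benzyloxy)-2-[4-(benzyloxy)phenyl]-4H-chromen-4-one, via β-diketone 7 (not isolated)
Conditions: LiN(SiMe3)2 (2.2 equiv), THF, −78 °C; then 6, −78 → 0 °C; then DMF, 80 °C
Reagents that add atoms: none
Why: Two equivalents of LiN(SiMe3)2 should turn 5 into its chelated lithium enolate, which is C-acylated at C3 by 6 (Claisen-type acylation, C2–C3 bond) and deprotonated again to the diketonate of 7; on heating in DMF the enolate oxygen of the new aroyl unit attacks C8a and expels fluoride through a Meisenheimer complex stabilised by the ortho C4 carbonyl (O1–C8a bond). The closest known reaction type is the base-mediated cyclisation of 1-(2-halophenyl)-1,3-diketones to chromones and flavones, run here in tandem with the acylation that makes the diketone. Ring C closes as a six-membered intramolecular SNAr (addition–elimination at the sp2 carbon C8a, exo with respect to the C8a–F bond). No stereocentre is formed: the product is the planar flavonol ether, and C2, C3 and C4 are set together in step 5. The step needs C- over O-acylation, which the lithium chelate of the α-benzyloxy enolate in a weakly polar medium should secure (any enol ester is returned to 7 by acyl transfer to remaining enolate). It also needs O- over C-arylation at a single site, which is secured because only the oxygen reaches C8a through a six-membered transition state and fluorine is the only leaving group on ring A.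

Step 4
Reactants: 5 2-(benzyloxy)-1-[3,4-bis(benzyloxy)-2-fluorophenyl]ethan-1-one; 9 3,4-bis(benzyloxy)benzoyl chloride
Product: 11 3,7,8-tris(benzyloxy)-2-[3,4-bis(benzyloxy)phenyl]-4H-chromen-4-one, via β-diketone 10 (not isolated)
Conditions: LiN(SiMe3)2 (2.2 equiv), THF, −78 °C; then 9, −78 → 0 °C; then DMF, 80 °C
Reagents that add atoms: none
Why: The same tandem Claisen-type C-acylation and intramolecular SNAr as in step 3 should build ring C of the lower unit from the common fluoro ketone, again without forming a stereocentre.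

Step 5
Reactants: 8 3,7,8-tris(benzyloxy)-2-[4-(benzyloxy)phenyl]-4H-chromen-4-one
Product: 13 (2R,3R,4R)-3,7,8-tris(benzyloxy)-2-[4-(benzyloxy)phenyl]chroman-4-ol (all-cis), via cis-flavanone 12 (not isolated)
Conditions: [Ru(cod)(2-methylallyl)2] (5 mol %), 1,3-bis[(R)-1-(naphthalen-1-yl)ethyl]-4,5-dihydroimidazolium tetrafluoroborate (10 mol %), KOt-Bu (12 mol %), H2 (100 bar), toluene, 40 °C
Reagents that add atoms: none
Why: Proposed new method: the chiral catalyst formed in situ from [Ru(cod)(2-methylallyl)2] and the N-heterocyclic carbene is expected to add H2 syn to the tetrasubstituted C2=C3 bond of the vinylogous ester from one enantioface (C2 and C3 set cis in flavanone 12) and then to reduce the C4 carbonyl anti to the axial 3-benzyloxy group (all-cis 13); the closest known reaction types are the ruthenium–carbene-catalysed asymmetric hydrogenation of flavones and chromones to cis-flavan-4-ols and the all-cis course of catalytic hydrogenation of flavonol ethers, which have not been shown on a 3-alkoxyflavone; the ligand enantiomer is to be chosen so that the (2R,3R) series results.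

Step 6
Reactants: 11 3,7,8-tris(benzyloxy)-2-[3,4-bis(benzyloxy)phenyl]-4H-chromen-4-one
Product: 15 (2R,3R,4R)-3,7,8-tris(benzyloxy)-2-[3,4-bis(benzyloxy)phenyl]chroman-4-ol (all-cis), via cis-flavanone 14 (not isolated)
Conditions: [Ru(cod)(2-methylallyl)2] (5 mol %), 1,3-bis[(R)-1-(naphthalen-1-yl)ethyl]-4,5-dihydroimidazolium tetrafluoroborate (10 mol %), KOt-Bu (12 mol %), H2 (100 bar), toluene, 40 °C
Reagents that add atoms: none
Why: Proposed new method: as in step 5, syn delivery of H2 to one face of the tetrasubstituted C2=C3 bond should set C2 and C3 cis (flavanone 14) and carbonyl reduction anti to the axial 3-benzyloxy group should give the all-cis alcohol; the closest known reaction type is the ruthenium–carbene-catalysed asymmetric hydrogenation of flavones to cis-flavan-4-ols, not yet shown on a 3-alkoxyflavone.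

Step 7
Reactants: 15 (2R,3R,4R)-3,7,8-tris(benzyloxy)-2-[3,4-bis(benzyloxy)phenyl]chroman-4-ol
Product: 16 (2R,3S,4S)-3,7,8-tris(benzyloxy)-2-[3,4-bis(benzyloxy)phenyl]-4-[(2,6-dimethylphenyl)sulfanyl]chromane (2,3-cis-3,4-trans)
Conditions: 2,6-dimethylbenzenethiol (3 equiv), BF3·OEt2 (1.2 equiv), CH2Cl2, −78 → −30 °C
Reagents that add atoms: 2,6-dimethylbenzenethiol, Cc1cccc(C)c1S
Why: BF3-promoted SN1 thiolysis of the benzylic C4 alcohol should give the 3,4-trans thioether, because the cation stabilised by the para 7-benzyloxy group and O1 is captured by the thiol anti to the axial 3-benzyloxy group; the hindered arylthio group then serves as a latent leaving group that hard Lewis acids are expected to leave intact at low temperature.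

Step 8
Reactants: 13 (2R,3R,4R)-3,7,8-tris(benzyloxy)-2-[4-(benzyloxy)phenyl]chroman-4-ol; 16 (2R,3S,4S)-3,7,8-tris(benzyloxy)-2-[3,4-bis(benzyloxy)phenyl]-4-[(2,6-dimethylphenyl)sulfanyl]chromane
Product: 17 (2R,3S,4S)-3,7,8-tris(benzyloxy)-2-[3,4-bis(benzyloxy)phenyl]-4-[(2,6-dimethylphenyl)sulfanyl]-6-{(2R,3R,4R)-3,7,8-tris(benzyloxy)-2-[4-(benzyloxy)phenyl]chroman-4-yl}chromane (upper unit 2,3-cis-3,4-trans)
Conditions: 16 (3 equiv), BF3·OEt2 (1.5 equiv), 4 Å molecular sieves, CH2Cl2, −78 → −30 °C, slow addition of 13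
Reagents that add atoms: none
Why: This is the standard Lewis-acid-mediated flavan-4-ol/arene condensation (Friedel–Crafts alkylation): the C4 cation of the 2,3-cis unit should be attacked anti to its 3-benzyloxy group by C6 of 16 (ortho to 7-OBn, para to the ring oxygen), giving the 3,4-trans, 2,4-trans C4–C6 bond, while the 2,6-dimethyl groups shield the sulfur of 16 and excess 16 suppresses self-condensation of 13.

Step 9
Reactants: 17 (the thioether dimer of step 8)
Product: 18 (2R,3R,4S)-3,7,8-tris(benzyloxy)-2-[3,4-bis(benzyloxy)phenyl]-6-{(2R,3R,4R)-3,7,8-tris(benzyloxy)-2-[4-(benzyloxy)phenyl]chroman-4-yl}chroman-4-ol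
Conditions: AgBF4 (2 equiv), NaHCO3, THF/H2O (5:1), 0 °C
Reagents that add atoms: water, O
Why: Thiophilic activation of the C4 sulfide by silver ion should generate the benzylic cation, which water in large excess captures anti to the 3-benzyloxy group (SN1 solvolysis) to set the 3,4-trans hydroxyl, while bicarbonate keeps the medium neutral so that the new benzylic alcohol and the interflavan bond are not re-ionised.

Step 10
Reactants: 18 (the nona-benzyl dimer of step 9)
Product: 19 (2R,3R,4S)-2-(3,4-dihydroxyphenyl)-6-[(2R,3R,4S)-3,7,8-trihydroxy-2-(4-hydroxyphenyl)chroman-4-yl]chromane-3,4,7,8-tetrol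
Conditions: H2 (1 atm), Pd(OH)2/C, THF/MeOH (1:1), 23 °C; filtration under argon
Reagents that add atoms: none
Why: Catalytic hydrogenolysis should cleave all nine benzyl ethers under neutral conditions without touching a stereocentre, and low pressure, a neutral medium and stopping at complete debenzylation should preserve the benzylic C4 hydroxyl and the benzylic ring C–O bonds.

**Compound list**

1 | 3-fluorobenzene-1,2-diol | Oc1cccc(F)c1O | starting material
2 | 1,2-bis(benzyloxy)-3-fluorobenzene | Fc1cccc(OCc2ccccc2)c1OCc1ccccc1 | intermediate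
3 | 2-(benzyloxy)-N-methoxy-N-methylacetamide | CON(C)C(=O)COCc1ccccc1 | starting material
4 | [3,4-bis(benzyloxy)-2-fluorophenyl]lithium | [Li]c1ccc(OCc2ccccc2)c(OCc2ccccc2)c1F | intermediate
5 | 2-(benzyloxy)-1-[3,4-bis(benzyloxy)-2-fluorophenyl]ethan-1-one | O=C(COCc1ccccc1)c1ccc(OCc2ccccc2)c(OCc2ccccc2)c1F | intermediate
6 | 4-(benzyloxy)benzoyl chloride | O=C(Cl)c1ccc(OCc2ccccc2)cc1 | starting material
7 | 2-(benzyloxy)-1-[3,4-bis(benzyloxy)-2-fluorophenyl]-3-[4-(benzyloxy)phenyl]propane-1,3-dione (stereolabile at C2) | O=C(c1ccc(OCc2ccccc2)cc1)C(OCc1ccccc1)C(=O)c1ccc(OCc2ccccc2)c(OCc2ccccc2)c1F | intermediate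
8 | 3,7,8-tris(benzyloxy)-2-[4-(benzyloxy)phenyl]-4H-chromen-4-one | O=c1c(OCc2ccccc2)c(-c2ccc(OCc3ccccc3)cc2)oc2c(OCc3ccccc3)c(OCc3ccccc3)ccc12 | intermediate
9 | 3,4-bis(benzyloxy)benzoyl chloride | O=C(Cl)c1ccc(OCc2ccccc2)c(OCc2ccccc2)c1 | starting material
10 | 2-(benzyloxy)-1-[3,4-bis(benzyloxy)-2-fluorophenyl]-3-[3,4-bis(benzyloxy)phenyl]propane-1,3-dione (stereolabile at C2) | O=C(c1ccc(OCc2ccccc2)c(OCc2ccccc2)c1)C(OCc1ccccc1)C(=O)c1ccc(OCc2ccccc2)c(OCc2ccccc2)c1F | intermediate
11 | 3,7,8-tris(benzyloxy)-2-[3,4-bis(benzyloxy)phenyl]-4H-chromen-4-one | O=c1c(OCc2ccccc2)c(-c2ccc(OCc3ccccc3)c(OCc3ccccc3)c2)oc2c(OCc3ccccc3)c(OCc3ccccc3)ccc12 | intermediate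
12 | (2R,3S)-3,7,8-tris(benzyloxy)-2-[4-(benzyloxy)phenyl]chroman-4-one (2,3-cis) | O=C1c2ccc(OCc3ccccc3)c(OCc3ccccc3)c2O[C@H](c2ccc(OCc3ccccc3)cc2)[C@@H]1OCc1ccccc1 | intermediate
13 | (2R,3R,4R)-3,7,8-tris(benzyloxy)-2-[4-(benzyloxy)phenyl]chroman-4-ol (all-cis) | O[C@@H]1c2ccc(OCc3ccccc3)c(OCc3ccccc3)c2O[C@H](c2ccc(OCc3ccccc3)cc2)[C@@H]1OCc1ccccc1 | intermediate
14 | (2R,3S)-3,7,8-tris(benzyloxy)-2-[3,4-bis(benzyloxy)phenyl]chroman-4-one (2,3-cis) | O=C1c2ccc(OCc3ccccc3)c(OCc3ccccc3)c2O[C@H](c2ccc(OCc3ccccc3)c(OCc3ccccc3)c2)[C@@H]1OCc1ccccc1 | intermediate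
15 | (2R,3R,4R)-3,7,8-tris(benzyloxy)-2-[3,4-bis(benzyloxy)phenyl]chroman-4-ol (all-cis) | O[C@@H]1c2ccc(OCc3ccccc3)c(OCc3ccccc3)c2O[C@H](c2ccc(OCc3ccccc3)c(OCc3ccccc3)c2)[C@@H]1OCc1ccccc1 | intermediate
16 | (2R,3S,4S)-3,7,8-tris(benzyloxy)-2-[3,4-bis(benzyloxy)phenyl]-4-[(2,6-dimethylphenyl)sulfanyl]chromane (2,3-cis-3,4-trans) | Cc1cccc(C)c1S[C@H]1c2ccc(OCc3ccccc3)c(OCc3ccccc3)c2O[C@H](c2ccc(OCc3ccccc3)c(OCc3ccccc3)c2)[C@@H]1OCc1ccccc1 | intermediate
17 | (2R,3S,4S)-3,7,8-tris(benzyloxy)-2-[3,4-bis(benzyloxy)phenyl]-4-[(2,6-dimethylphenyl)sulfanyl]-6-{(2R,3R,4R)-3,7,8-tris(benzyloxy)-2-[4-(benzyloxy)phenyl]chroman-4-yl}chromane | c5ccccc5COc1ccc([C@H]2Oc3c(ccc(OCc5ccccc5)c3OCc5ccccc5)[C@H](c3cc4c(c(OCc5ccccc5)c3OCc5ccccc5)O[C@H](c3ccc(OCc5ccccc5)c(OCc5ccccc5)c3)[C@H](OCc5ccccc5)[C@H]4Sc5c(C)cccc5C)[C@H]2OCc5ccccc5)cc1 | intermediate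
18 | (2R,3R,4S)-3,7,8-tris(benzyloxy)-2-[3,4-bis(benzyloxy)phenyl]-6-{(2R,3R,4R)-3,7,8-tris(benzyloxy)-2-[4-(benzyloxy)phenyl]chroman-4-yl}chroman-4-ol | c5ccccc5COc1ccc([C@H]2Oc3c(ccc(OCc5ccccc5)c3OCc5ccccc5)[C@H](c3cc4c(c(OCc5ccccc5)c3OCc5ccccc5)O[C@H](c3ccc(OCc5ccccc5)c(OCc5ccccc5)c3)[C@H](OCc5ccccc5)[C@H]4O)[C@H]2OCc5ccccc5)cc1 | intermediate
19 | (2R,3R,4S)-2-(3,4-dihydroxyphenyl)-6-[(2R,3R,4S)-3,7,8-trihydroxy-2-(4-hydroxyphenyl)chroman-4-yl]chromane-3,4,7,8-tetrol | Oc1ccc([C@H]2Oc3c(ccc(O)c3O)[C@H](c3cc4c(c(O)c3O)O[C@H](c3ccc(O)c(O)c3)[C@H](O)[C@H]4O)[C@H]2O)cc1 | target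

**Step count and risks**

Total step count: 10. Longest linear sequence: 8 steps (steps 1, 2, 4, 6, 7, 8, 9, 10).

The three steps most likely to fail:

Step 5. The hydrogenation may be slow or poorly face-selective at the tetrasubstituted enol-ether double bond, and the alkoxide base may epimerise C3 of flavanone 12 before the carbonyl is reduced, leading into the 2,3-trans series. The fallback sets C2 and C3 by auxiliary chemistry and closes the two ring C bonds one after the other. The boron enolate of commercial (S)-4-benzyl-3-[(benzyloxy)acetyl]oxazolidin-2-one (Bu2BOTf, i-Pr2NEt, CH2Cl2, −78 → 0 °C) adds to 4-(benzyloxy)benzaldehyde in an Evans syn-glycolate aldol reaction to give (S)-4-benzyl-3-{(2S,3R)-2-(benzyloxy)-3-[4-(benzyloxy)phenyl]-3-hydroxypropanoyl}oxazolidin-2-one F1. Transamidation (MeONHMe·HCl, AlMe3, CH2Cl2) gives (2S,3R)-2-(benzyloxy)-3-[4-(benzyloxy)phenyl]-3-hydroxy-N-methoxy-N-methylpropanamide F2. Its hydroxyl is masked as the magnesium alkoxide (i-PrMgCl, 1 equiv), and aryllithium 4, made from 2 as in step 2, is added at −78 °C to give (2S,3R)-2-(benzyloxy)-1-[3,4-bis(benzyloxy)-2-fluorophenyl]-3-[4-(benzyloxy)phenyl]-3-hydroxypropan-1-one F3. Cs2CO3 in MeCN at 0 °C closes the O1–C8a bond by SNAr to flavanone 12, which is reduced at once with NaBH4 (MeOH/THF, −20 °C). This fallback sets out from 2 and comes back to the route at 13.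

Step 6. The same processes threaten the lower unit: unselective hydrogen delivery to the tetrasubstituted double bond and epimerisation at C3 of 14. The fallback is the same auxiliary sequence with 3,4-bis(benzyloxy)benzaldehyde. The Evans syn-glycolate aldol gives (S)-4-benzyl-3-{(2S,3R)-2-(benzyloxy)-3-[3,4-bis(benzyloxy)phenyl]-3-hydroxypropanoyl}oxazolidin-2-one F4. Transamidation gives (2S,3R)-2-(benzyloxy)-3-[3,4-bis(benzyloxy)phenyl]-3-hydroxy-N-methoxy-N-methylpropanamide F5. Addition of aryllithium 4 to its magnesium alkoxide gives (2S,3R)-2-(benzyloxy)-1-[3,4-bis(benzyloxy)-2-fluorophenyl]-3-[3,4-bis(benzyloxy)phenyl]-3-hydroxypropan-1-one F6. SNAr ring closure (Cs2CO3, MeCN, 0 °C) gives flavanone 14, which is reduced with NaBH4. This fallback sets out from 2 and comes back to the route at 15.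

Step 8. The C4 cation of 13 may be captured by ring A of a second molecule of 13 (self-condensation and oligomerisation) in competition with 16, and the arylthio group may be transferred between units. The fallback blocks the nucleophilic position of the electrophile. 13 is brominated at C6 of ring A (NBS, CH2Cl2, −20 °C) to give (2R,3R,4R)-6-bromo-3,7,8-tris(benzyloxy)-2-[4-(benzyloxy)phenyl]chroman-4-ol F7. Coupling with 16 under the conditions of step 8 gives the 6-bromo analogue of 17 (bromine at C6 of the upper unit, all stereocentres as in 17) F8. Hydrolysis under the conditions of step 9 gives the 6-bromo analogue of 18 F9. Hydrogenolysis with H2, Pd(OH)2/C and Et3N in THF/MeOH removes the benzyl ethers and the bromine together. This fallback sets out from 13 and comes back to the route at 19.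

**Further compounds**

F1 | step 5 | (S)-4-benzyl-3-{(2S,3R)-2-(benzyloxy)-3-[4-(benzyloxy)phenyl]-3-hydroxypropanoyl}oxazolidin-2-one | O=C1OC[C@H](Cc2ccccc2)N1C(=O)[C@@H](OCc1ccccc1)[C@H](O)c1ccc(OCc2ccccc2)cc1
F2 | step 5 | (2S,3R)-2-(benzyloxy)-3-[4-(benzyloxy)phenyl]-3-hydroxy-N-methoxy-N-methylpropanamide | CON(C)C(=O)[C@@H](OCc1ccccc1)[C@H](O)c1ccc(OCc2ccccc2)cc1
F3 | step 5 | (2S,3R)-2-(benzyloxy)-1-[3,4-bis(benzyloxy)-2-fluorophenyl]-3-[4-(benzyloxy)phenyl]-3-hydroxypropan-1-one | O=C(c1ccc(OCc2ccccc2)c(OCc2ccccc2)c1F)[C@@H](OCc1ccccc1)[C@H](O)c1ccc(OCc2ccccc2)cc1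
F4 | step 6 | (S)-4-benzyl-3-{(2S,3R)-2-(benzyloxy)-3-[3,4-bis(benzyloxy)phenyl]-3-hydroxypropanoyl}oxazolidin-2-one | O=C1OC[C@H](Cc2ccccc2)N1C(=O)[C@@H](OCc1ccccc1)[C@H](O)c1ccc(OCc2ccccc2)c(OCc2ccccc2)c1
F5 | step 6 | (2S,3R)-2-(benzyloxy)-3-[3,4-bis(benzyloxy)phenyl]-3-hydroxy-N-methoxy-N-methylpropanamide | CON(C)C(=O)[C@@H](OCc1ccccc1)[C@H](O)c1ccc(OCc2ccccc2)c(OCc2ccccc2)c1
F6 | step 6 | (2S,3R)-2-(benzyloxy)-1-[3,4-bis(benzyloxy)-2-fluorophenyl]-3-[3,4-bis(benzyloxy)phenyl]-3-hydroxypropan-1-one | O=C(c1ccc(OCc2ccccc2)c(OCc2ccccc2)c1F)[C@@H](OCc1ccccc1)[C@H](O)c1ccc(OCc2ccccc2)c(OCc2ccccc2)c1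
F7 | step 8 | (2R,3R,4R)-6-bromo-3,7,8-tris(benzyloxy)-2-[4-(benzyloxy)phenyl]chroman-4-ol | O[C@@H]1c2cc(Br)c(OCc3ccccc3)c(OCc3ccccc3)c2O[C@H](c2ccc(OCc3ccccc3)cc2)[C@@H]1OCc1ccccc1
F8 | step 8 | 6-bromo analogue of 17 (bromine at C6 of the upper unit, stereocentres as in 17) | c5ccccc5COc1ccc([C@H]2Oc3c(cc(Br)c(OCc5ccccc5)c3OCc5ccccc5)[C@H](c3cc4c(c(OCc5ccccc5)c3OCc5ccccc5)O[C@H](c3ccc(OCc5ccccc5)c(OCc5ccccc5)c3)[C@H](OCc5ccccc5)[C@H]4Sc5c(C)cccc5C)[C@H]2OCc5ccccc5)cc1
F9 | step 8 | 6-bromo analogue of 18 (bromine at C6 of the upper unit, stereocentres as in 18) | c5ccccc5COc1ccc([C@H]2Oc3c(cc(Br)c(OCc5ccccc5)c3OCc5ccccc5)[C@H](c3cc4c(c(OCc5ccccc5)c3OCc5ccccc5)O[C@H](c3ccc(OCc5ccccc5)c(OCc5ccccc5)c3)[C@H](OCc5ccccc5)[C@H]4O)[C@H]2OCc5ccccc5)cc1
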